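**Retrosynthetic overview**
1. Target ⇒ last step: the CH2 bridge is made by a Mannich-type methylene transfer between C3 of the pyranone and the one free ring carbon of the prenylated (S)-acylphloroglucinol.
2. Pyranone ⇒ key step: the ring is closed at the lactone C–O bond (ketone-enol oxygen onto an acylketene). The open chain comes from methylketene dimer (two propionyl chloride units) plus the C2 unit of Meldrum's acid.
3. Arene half ⇒ C-prenylation of the acylphloroglucinol ⇐ Friedel–Crafts acylation of phloroglucinol with (S)-2-methylbutanoic acid (chiral pool, the only stereocentre).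
4. Ring order: the benzene ring is bought; the pyranone is the only ring built (step 3); the two rings are joined last (step 4).

Assumption: the target is taken as drawn, with the (S)-2-methylbutanoyl group as its only stereocentre; a one-flask sequence without isolation is counted as one step; yields are estimates.

**Route**

Step 1
Reactants: 1 (S)-2-methylbutanoic acid; 2 phloroglucinol (benzene-1,3,5-triol, anhydrous)
Product: 4 (S)-2-methyl-1-(2,4,6-trihydroxyphenyl)butan-1-one, via (S)-2-methylbutanoyl chloride 3 (not isolated)
Conditions: (COCl)2 (1.0 equiv), DMF (cat.), CH2Cl2, 0 °C → rt; then added to 2, AlCl3 (3.5 equiv), CH2Cl2/MeNO2, 0 °C → rt; aq. HCl work-up (est. 60–70%)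
Reagents that add atoms: none
Why: Friedel–Crafts acylation of the symmetrical, highly activated phloroglucinol by the acid chloride made in the flask (AlCl3 also converts any O-acyl ester to the ketone by Fries rearrangement); the (S) stereocentre is carried unchanged from the chiral-pool acid because no base is present and the mixture stays at or below rt (ee checked by chiral HPLC on 4).

Step 2
Reactants: 4 (S)-2-methyl-1-(2,4,6-trihydroxyphenyl)butan-1-one
Product: 5 (S)-2-methyl-1-[2,4,6-trihydroxy-3-(3-methylbut-2-en-1-yl)phenyl]butan-1-one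
Conditions: prenyl bromide (1.0 equiv), 10% aq. KOH, 0 °C, N2; then 1 M HCl (est. 35–45%, unreacted 4 recycled)
Reagents that add atoms: prenyl bromide (1-bromo-3-methylbut-2-ene), CC(C)=CCBr
Why: Ambident phenoxide alkylation (C-prenylation): in water the hydrogen-bonded polyphenoxide reacts with prenyl bromide at ring carbon, the two free positions are equivalent so a single mono-C-prenyl isomer forms, and the α-stereocentre survives because the aryl ketone of a phenoxide is not enolised at 0 °C.

Step 3
Reactants: 6 propionyl chloride (two molecules are built in); 7 Meldrum's acid (2,2-dimethyl-1,3-dioxane-4,6-dione)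
Product: 12 6-ethyl-4-hydroxy-5-methyl-2H-pyran-2-one, via methylketene 8 (not isolated), via methylketene dimer 9 (not isolated), via acyl Meldrum's acid 10 (not isolated), via acylketene 11 (not isolated)
Conditions: 6 (2.6 equiv, added over 2 h), Et3N (2.7 equiv), CH2Cl2, 0 °C → rt; then 7 (1.0 equiv), Et3N (1.1 equiv), DMAP (10 mol %), rt; then HCl (4 M in dioxane, 1.3 equiv), PhMe, 90 °C (CH2Cl2 distilled out); NaHCO3 extraction, acidification (projected 35–50%)
Reagents that add atoms: none
Why: Proposed new method: a formal C2 ring expansion of a ketene-dimer β-lactone to a 4-hydroxy-2-pyranone — Et3N dehydrochlorinates 6 to methylketene 8 and catalyses its [2+2] dimerisation to β-lactone 9; DMAP opens the strained acyl C–O bond of 9 (its other ring carbon is sp2, so only acyl attack is possible) to a β-ketoacylpyridinium that C-acylates the Meldrum's acid anion, giving 10; after protonation 10 loses acetone and CO2 by the usual retro-[4+2] fragmentation to acylketene 11, and the enol oxygen of its ethyl ketone (the former lactone oxygen) adds to the ketene carbon in a 6-membered C–O ring closure made irreversible by tautomerisation to the aromatic pyranone, which also erases the racemic stereocentre of 9; the closest known reaction types are acyl transfer from ketene dimers to amines and alcohols, acetoacetylation of Meldrum's acid by diketene, and acylketene-to-pyranone cyclisation of 6-(2-oxoalkyl)-1,3-dioxin-4-ones, whereas C-acyl transfer from an alkylketene dimer to Meldrum's acid and the one-flask cascade to a 5,6-dialkyl pyranone have, to my knowledge, not been shown.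

Step 4
Reactants: 12 6-ethyl-4-hydroxy-5-methyl-2H-pyran-2-one; 5 (S)-2-methyl-1-[2,4,6-trihydroxy-3-(3-methylbut-2-en-1-yl)phenyl]butan-1-one
Product: 15 6-ethyl-4-hydroxy-5-methyl-3-{[2,4,6-trihydroxy-3-(3-methylbut-2-en-1-yl)-5-[(2S)-2-methylbutanoyl]phenyl]methyl}-2H-pyran-2-one, via pyranone Mannich base 13 (not isolated), via 3-methylidenepyrandione 14 (not isolated)
Conditions: 12, CH2=NMe2+ I− (1.0 equiv), MeCN, rt, 1 h; then 5 (1.1 equiv), 50 °C (est. 50–60%)
Reagents that add atoms: Eschenmoser's salt (N,N-dimethylmethyleneiminium iodide), C=[N+](C)C.[I-]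
Why: Mannich reaction of the pyranone enol gives 13, which eliminates Me2NH to the Michael acceptor 14; the only unsubstituted, doubly OH-activated ring carbon of 5 adds to it (Friedel–Crafts-type conjugate addition) and both rings re-aromatise, pre-forming 13 before 5 is added keeps the methylene-bis-pyranone homodimer low, and no stereocentre is formed while the remote (S) centre is untouched under these near-neutral conditions.

**Compound list**
1 | (S)-2-methylbutanoic acid | CC[C@H](C)C(=O)O | starting material
2 | phloroglucinol (benzene-1,3,5-triol) | Oc1cc(O)cc(O)c1 | starting material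
3 | (S)-2-methylbutanoyl chloride | CC[C@H](C)C(=O)Cl | intermediate
4 | (S)-2-methyl-1-(2,4,6-trihydroxyphenyl)butan-1-one | CC[C@H](C)C(=O)c1c(O)cc(O)cc1O | intermediate
5 | (S)-2-methyl-1-[2,4,6-trihydroxy-3-(3-methylbut-2-en-1-yl)phenyl]butan-1-one | CC[C@H](C)C(=O)c1c(O)cc(O)c(CC=C(C)C)c1O | intermediate
6 | propionyl chloride | CCC(=O)Cl | starting material
7 | Meldrum's acid (2,2-dimethyl-1,3-dioxane-4,6-dione) | CC1(C)OC(=O)CC(=O)O1 | starting material
8 | methylketene (prop-1-en-1-one) | CC=C=O | intermediate
9 | methylketene dimer, (Z)-4-ethylidene-3-methyloxetan-2-one, racemic at C3 | C/C=C1\OC(=O)C1C | intermediate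
10 | acyl Meldrum's acid, 5-(1-hydroxy-2-methyl-3-oxopentylidene)-2,2-dimethyl-1,3-dioxane-4,6-dione, racemic | CCC(=O)C(C)C(O)=C1C(=O)OC(C)(C)OC1=O | intermediate
11 | acylketene, 4-methyl-3,5-dioxohept-1-en-1-one, racemic | CCC(=O)C(C)C(=O)C=C=O | intermediate
12 | 6-ethyl-4-hydroxy-5-methyl-2H-pyran-2-one | CCc1oc(=O)cc(O)c1C | intermediate
13 | pyranone Mannich base, 3-[(dimethylamino)methyl]-6-ethyl-4-hydroxy-5-methyl-2H-pyran-2-one | CCc1oc(=O)c(CN(C)C)c(O)c1C | intermediate
14 | 6-ethyl-5-methyl-3-methylidene-2H-pyran-2,4(3H)-dione | CCC1=C(C)C(=O)C(=C)C(=O)O1 | intermediate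
15 | 6-ethyl-4-hydroxy-5-methyl-3-{[2,4,6-trihydroxy-3-(3-methylbut-2-en-1-yl)-5-[(2S)-2-methylbutanoyl]phenyl]methyl}-2H-pyran-2-one (CNP0209307.1) | CCc1oc(=O)c(Cc2c(O)c(CC=C(C)C)c(O)c(C(=O)[C@@H](C)CC)c2O)c(O)c1C | target

**Step count and risks**

Total step count: 4 (step 3 is a one-flask, three-stage operation). Longest linear sequence: 3 steps (1 → 2 → 4 from phloroglucinol); the pyranone branch is 2 steps (3 → 4).

Steps most likely to fail:

Step 3 (the proposed new cascade). The risks are sluggish C-acyl transfer from the hindered alkylketene dimer, methylketene oligomers (notably the 3-methyl pyranone trimer) and O-acylation. The fallback uses known chemistry only, sets out from 6 and 7 and comes back at 12. Acylation of 7 with 6 (pyridine, CH2Cl2, 0 °C) gives 5-(1-hydroxypropylidene)-2,2-dimethyl-1,3-dioxane-4,6-dione F1. Ethanolysis at reflux turns it into ethyl 3-oxopentanoate F2 (also a cheap catalogue compound, so in practice the detour is two operations). Its dianion (NaH, then n-BuLi, THF, 0 °C) is acylated at the γ-carbon with methyl propionate (β-keto ester dianion acylation) to ethyl 4-methyl-3,5-dioxoheptanoate F3. DBU in toluene at reflux lactonises F3 to 12.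

Step 2 (mono-C-prenylation). The risks are di-prenylation, O-prenylation and a modest yield. The fallback sets out from 4 and comes back at 5 by putting the prenyl group on oxygen first. K2CO3 and prenyl bromide in acetone alkylate only the non-chelated para hydroxyl, giving the aryl prenyl ether (S)-1-[2,6-dihydroxy-4-(3-methylbut-2-en-1-yloxy)phenyl]-2-methylbutan-1-one F4. Magnesium silicate MgSiO3 (Florisil) in toluene at 110 °C then moves the prenyl group by a formal [1,3] oxygen-to-carbon shift to the ortho ring carbon, which gives 5.

Step 4 (methylene bridge). The risks are the methylene-bis-pyranone homodimer and acid-promoted chroman formation from the prenyl group. The fallback sets out from 5 and comes back at 15 by reversing the roles of the partners. Compound 5 and CH2=NMe2+ I− in MeCN give the benzylic Mannich base (S)-1-{3-[(dimethylamino)methyl]-2,4,6-trihydroxy-5-(3-methylbut-2-en-1-yl)phenyl}-2-methylbutan-1-one F5, which is isolated. Heated with 12 in dioxane at 90 °C it loses dimethylamine to the ortho-quinone methide 3,5-dihydroxy-6-methylidene-4-[(2S)-2-methylbutanoyl]-2-(3-methylbut-2-en-1-yl)cyclohexa-2,4-dien-1-one F6, which 12 traps at C3 by Michael addition to give 15.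

**Further compounds**
F1 | step 3 | 5-(1-hydroxypropylidene)-2,2-dimethyl-1,3-dioxane-4,6-dione | CCC(O)=C1C(=O)OC(C)(C)OC1=O
F2 | step 3 | ethyl 3-oxopentanoate | CCC(=O)CC(=O)OCC
F3 | step 3 | ethyl 4-methyl-3,5-dioxoheptanoate (racemic) | CCC(=O)C(C)C(=O)CC(=O)OCC
F4 | step 2 | (S)-1-[2,6-dihydroxy-4-(3-methylbut-2-en-1-yloxy)phenyl]-2-methylbutan-1-one | CC[C@H](C)C(=O)c1c(O)cc(OCC=C(C)C)cc1O
F5 | step 4 | (S)-1-{3-[(dimethylamino)methyl]-2,4,6-trihydroxy-5-(3-methylbut-2-en-1-yl)phenyl}-2-methylbutan-1-one | CC[C@H](C)C(=O)c1c(O)c(CN(C)C)c(O)c(CC=C(C)C)c1O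
F6 | step 4 | 3,5-dihydroxy-6-methylidene-4-[(2S)-2-methylbutanoyl]-2-(3-methylbut-2-en-1-yl)cyclohexa-2,4-dien-1-one | CC[C@H](C)C(=O)C1=C(O)C(=C)C(=O)C(CC=C(C)C)=C1O
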